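**Retrosynthetic overview**

1. Target 31 ⇐ diol 30 (late angeloylation of O8) ⇐ bis-silyl macrolactone 29.
2. 29 ⇐ open-chain (Z)-alkenyl iodide / aldehyde / acrylate ester 26 in one operation: Nozaki–Hiyama–Kishi closure of C5–C6 (ring A, ten-membered carbocycle), then attack of the new O6 alkoxide on C12 (ring B, γ-lactone).
3. Enabling feature: C6 is both the carbinol carbon allylic to the (Z)-C4=C5 alkene of ring A and the alkoxy carbon of ring B, 1,4 to the C12 acyl carbon through C7–C11. An alkenylmetal/aldehyde addition therefore creates a γ-alkoxide poised to lactonise.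
4. 26 ⇐ aldehyde 16 + allylboronate 21: anti-selective, catalyst-controlled 2-alkoxycarbonylallylboration forms C7–C8, sets C7 and C8 and creates the C11=C13 methylene.
5. 16 ⇐ alkyne 10 (from (S)-2-methylglycidol, carries C10) + (Z)-iodoenal 4 (from propargyl alcohol): asymmetric alkenylzinc addition forms C2–C3, sets C3 and the E-C1=C2 alkene. No ring exists before step 17; then ring A, then ring B.

Key step: step 17

Assumption: germacrane numbering is used (ring carbons C1–C10, lactone carbons C11–C13), and the target is taken exactly as drawn, i.e. 1E,4Z with a cis-fused 12,6-lactone (3R,6R,7S,8R,10R).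

**Route**

Step 1
Reactants: 1 prop-2-yn-1-ol
Product: 3 (Z)-3-iodo-2-methylprop-2-en-1-ol, via oxamagnesacycle 2 (not isolated)
Conditions: MeMgBr (3 equiv), CuI (10 mol%), THF, −10 °C → rt; then I2, −78 → 0 °C
Reagents that add atoms: methylmagnesium bromide, C[Mg]Br; iodine, II
Why: Copper-catalysed anti-carbomagnesiation of the propargylic alkoxide puts the methyl group on the internal carbon and magnesium on the terminal carbon cis to CH2O (chelate 2), so iodinolysis with retention should give the Z-alkenyl iodide.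

Step 2
Reactants: 3 (Z)-3-iodo-2-methylprop-2-en-1-ol
Product: 4 (Z)-3-iodo-2-methylprop-2-enal
Conditions: MnO2, CH2Cl2, rt, dark
Reagents that add atoms: none
Why: Allylic oxidation with MnO2 is neutral and should leave the alkenyl iodide and its Z geometry intact.

Step 3
Reactants: 5 (S)-2-methylglycidol
Product: 6 (2R)-2,5-dimethylhex-4-ene-1,2-diol
Conditions: 2-methyl-1-propenylmagnesium bromide (3 equiv), CuI (10 mol%), THF, −40 → 0 °C
Reagents that add atoms: 2-methyl-1-propenylmagnesium bromide, CC(C)=C[Mg]Br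
Why: Copper-catalysed Grignard opening (SN2) of the 2,2-disubstituted epoxide at its CH2 terminus leaves the quaternary stereocentre (future C10) untouched and installs C8 as a trisubstituted alkene, a masked aldehyde.

Step 4
Reactants: 6 (2R)-2,5-dimethylhex-4-ene-1,2-diol
Product: 7 (2R)-2,5-dimethyl-1,2-bis(triethylsilyloxy)hex-4-ene
Conditions: TESOTf (2.5 equiv), 2,6-lutidine, CH2Cl2, −78 → 0 °C
Reagents that add atoms: triethylsilyl triflate, CC[Si](CC)(CC)OS(=O)(=O)C(F)(F)F
Why: Silyl triflate silylation covers both the primary and the hindered tertiary hydroxyl, the latter as the C10 protecting group that is carried to step 18.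

Step 5
Reactants: 7 (2R)-2,5-dimethyl-1,2-bis(triethylsilyloxy)hex-4-ene
Product: 9 (2R)-2,5-dimethyl-2-(triethylsilyloxy)hex-4-enal, via alkoxysulfonium chloride 8 (not isolated)
Conditions: (COCl)2, DMSO, CH2Cl2, −78 → −30 °C; then Et3N, −78 °C → rt
Reagents that add atoms: none
Why: Under Swern conditions a primary triethylsilyl ether is converted directly into the aldehyde (silyl transfer to the activated sulfoxide, then ylide fragmentation) while the tertiary silyl ether is inert, and the α-carbon is quaternary so it cannot epimerise.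

Step 6
Reactants: 9 (2R)-2,5-dimethyl-2-(triethylsilyloxy)hex-4-enal
Product: 10 triethyl{[(3R)-3,6-dimethylhept-5-en-1-yn-3-yl]oxy}silane
Conditions: dimethyl (1-diazo-2-oxopropyl)phosphonate, K2CO3, MeOH, 0 °C → rt
Reagents that add atoms: dimethyl (1-diazo-2-oxopropyl)phosphonate, CC(=O)C(=[N+]=[N-])P(=O)(OC)OC
Why: Seyferth–Gilbert homologation with the Ohira–Bestmann reagent turns the non-enolisable aldehyde into the terminal alkyne (C1≡C2) without touching the quaternary centre.

Step 7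
Reactants: 10 triethyl{[(3R)-3,6-dimethylhept-5-en-1-yn-3-yl]oxy}silane; 4 (Z)-3-iodo-2-methylprop-2-enal
Product: 13 (1Z,3R,4E,6R)-1-iodo-2,6,9-trimethyl-6-(triethylsilyloxy)deca-1,4,8-trien-3-ol, via alkenylborane 11 (not isolated), via alkenylzinc 12 (not isolated)
Conditions: Cy2BH, toluene, 0 °C → rt; Me2Zn, −78 °C; (+)-MIB (10 mol%), then 4, −20 → 0 °C; aq. NH4Cl
Reagents that add atoms: none
Why: Syn hydroboration of the terminal alkyne fixes the E-C1=C2 geometry, boron-to-zinc transmetalation gives an alkenylzinc, and amino-alcohol-catalysed asymmetric alkenylzinc addition sets C3 as R by delivery to the Re face of 4 (the (+)-ligand is chosen because the (−)-ligand is known for Si-face delivery), while the trisubstituted alkene is too hindered for Cy2BH and the alkenyl iodide is inert to organozinc.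

Step 8
Reactants: 13 (1Z,3R,4E,6R)-1-iodo-2,6,9-trimethyl-6-(triethylsilyloxy)deca-1,4,8-trien-3-ol
Product: 14 (1Z,3R,4E,6R)-1-iodo-2,6,9-trimethyl-6-(triethylsilyloxy)deca-1,4,8-trien-3-yl acetate
Conditions: Ac2O, pyridine, DMAP (cat.), CH2Cl2, 0 °C
Reagents that add atoms: acetic anhydride, CC(=O)OC(C)=O
Why: DMAP-catalysed acylation installs the C3 acetate of the target on the only free hydroxyl.

Step 9
Reactants: 14 (1Z,3R,4E,6R)-1-iodo-2,6,9-trimethyl-6-(triethylsilyloxy)deca-1,4,8-trien-3-yl acetate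
Product: 16 (1Z,3R,4E,6R)-1-iodo-2,6-dimethyl-8-oxo-6-(triethylsilyloxy)octa-1,4-dien-3-yl acetate, via vicinal diol 15 (not isolated)
Conditions: OsO4 (2 mol%), NMO, acetone/H2O, 0 °C; then NaIO4, THF/pH 7 buffer, 0 °C
Reagents that add atoms: N-methylmorpholine N-oxide, C[N+]1([O-])CCOCC1 (oxygen relayed through osmium tetroxide, O=[Os](=O)(=O)=O)
Why: Upjohn dihydroxylation should select the electron-rich trisubstituted alkene over the hindered, doubly allylically oxygenated C1=C2 alkene and the alkenyl iodide, and Malaprade cleavage of the diol then unveils the C8 aldehyde.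

Step 10
Reactants: 1 prop-2-yn-1-ol
Product: 17 1-methoxy-4-[(prop-2-yn-1-yloxy)methyl]benzene
Conditions: NaH, 4-methoxybenzyl chloride, Bu4NI (cat.), THF/DMF, 0 °C → rt
Reagents that add atoms: 4-methoxybenzyl chloride, COc1ccc(CCl)cc1
Why: Williamson etherification protects the future C6 oxygen as a PMB ether that can later be removed oxidatively under neutral conditions.

Step 11
Reactants: 17 1-methoxy-4-[(prop-2-yn-1-yloxy)methyl]benzene
Product: 19 methyl 4-[(4-methoxybenzyl)oxy]but-2-ynoate, via lithium acetylide 18 (not isolated)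
Conditions: n-BuLi, THF, −78 °C; then ClCO2Me, −78 → 0 °C
Reagents that add atoms: methyl chloroformate, COC(=O)Cl
Why: C-acylation of the lithium acetylide with a chloroformate gives the ynoate that carries C6, C7, C11 and C12.

Step 12
Reactants: 19 methyl 4-[(4-methoxybenzyl)oxy]but-2-ynoate
Product: 21 methyl (2Z)-4-[(4-methoxybenzyl)oxy]-2-[(4,4,5,5-tetramethyl-1,3,2-dioxaborolan-2-yl)methyl]but-2-enoate, via alkenylalane 20 (not isolated)
Conditions: DIBAL-H, HMPA, THF, 0 °C; then ICH2Bpin, 0 °C → rt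
Reagents that add atoms: 2-(iodomethyl)-4,4,5,5-tetramethyl-1,3,2-dioxaborolane, CC1(C)OB(CI)OC1(C)C
Why: Conjugate syn-hydroalumination of the ynoate gives the α-alumino enoate with H and Al cis, and alkenyl transfer to boron with 1,2-metallate shift and loss of iodide (Matteson-type homologation) should give the allylboronate with CH2B cis to H, i.e. the E-crotyl-type geometry needed for an anti adduct.

Step 13
Reactants: 16 (1Z,3R,4E,6R)-1-iodo-2,6-dimethyl-8-oxo-6-(triethylsilyloxy)octa-1,4-dien-3-yl acetate; 21 methyl (2Z)-4-[(4-methoxybenzyl)oxy]-2-[(4,4,5,5-tetramethyl-1,3,2-dioxaborolan-2-yl)methyl]but-2-enoate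
Product: 23 methyl (3R,4R,6R,7E,9R,10Z)-9-acetoxy-4-hydroxy-11-iodo-3-{[(4-methoxybenzyl)oxy]methyl}-6,10-dimethyl-2-methylidene-6-(triethylsilyloxy)undeca-7,10-dienoate, via pinacol borate 22 (not isolated)
Conditions: (S)-TRIP (10 mol%), 4 Å MS, toluene, −30 → 0 °C; pH 7 buffer work-up
Reagents that add atoms: none
Why: Chiral phosphoric acid-catalysed allylboration through a closed Zimmerman–Traxler chair converts the E-crotyl-type boronate into the anti C7/C8 adduct and creates the C11=C13 methylene, with the (S)-acid chosen for Si-face addition to the aldehyde (the (R)-acid is known for Re-face delivery) so that C8 is R and C7 follows, and the adduct stays O-borylated until work-up so it cannot lactonise during the reaction.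

Step 14
Reactants: 23 methyl (3R,4R,6R,7E,9R,10Z)-9-acetoxy-4-hydroxy-11-iodo-3-{[(4-methoxybenzyl)oxy]methyl}-6,10-dimethyl-2-methylidene-6-(triethylsilyloxy)undeca-7,10-dienoate
Product: 24 methyl (3R,4R,6R,7E,9R,10Z)-9-acetoxy-11-iodo-3-{[(4-methoxybenzyl)oxy]methyl}-6,10-dimethyl-2-methylidene-4,6-bis(triethylsilyloxy)undeca-7,10-dienoate
Conditions: TESOTf, 2,6-lutidine, CH2Cl2, −78 °C
Reagents that add atoms: triethylsilyl triflate, CC[Si](CC)(CC)OS(=O)(=O)C(F)(F)F
Why: Fast low-temperature silylation caps O8 before it can lactonise onto the C12 ester, so that C12 stays available for O6 in step 17.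

Step 15
Reactants: 24 methyl (3R,4R,6R,7E,9R,10Z)-9-acetoxy-11-iodo-3-{[(4-methoxybenzyl)oxy]methyl}-6,10-dimethyl-2-methylidene-4,6-bis(triethylsilyloxy)undeca-7,10-dienoate
Product: 25 methyl (3R,4R,6R,7E,9R,10Z)-9-acetoxy-3-(hydroxymethyl)-11-iodo-6,10-dimethyl-2-methylidene-4,6-bis(triethylsilyloxy)undeca-7,10-dienoate
Conditions: DDQ, CH2Cl2/pH 7 buffer, 0 °C; crude product used at once
Reagents that add atoms: none
Why: Oxidative PMB cleavage with DDQ is neutral and should spare the silyl ethers, the acetate and the alkenyl iodide, and the cold buffered medium keeps the primary γ-hydroxy ester from lactonising before it is oxidised.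

Step 16
Reactants: 25 methyl (3R,4R,6R,7E,9R,10Z)-9-acetoxy-3-(hydroxymethyl)-11-iodo-6,10-dimethyl-2-methylidene-4,6-bis(triethylsilyloxy)undeca-7,10-dienoate
Product: 26 methyl (3S,4R,6R,7E,9R,10Z)-9-acetoxy-3-formyl-11-iodo-6,10-dimethyl-2-methylidene-4,6-bis(triethylsilyloxy)undeca-7,10-dienoate
Conditions: DMP, NaHCO3, CH2Cl2, 0 °C; used directly
Reagents that add atoms: none
Why: Buffered Dess–Martin oxidation is base-free and should therefore deliver the C6 aldehyde without epimerising C7 or moving the C11=C13 alkene into conjugation.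

Step 17
Reactants: 26 methyl (3S,4R,6R,7E,9R,10Z)-9-acetoxy-3-formyl-11-iodo-6,10-dimethyl-2-methylidene-4,6-bis(triethylsilyloxy)undeca-7,10-dienoate
Product: 29 (3aR,4R,6R,7E,9R,10Z,11aR)-6,10-dimethyl-3-methylidene-2-oxo-4,6-bis(triethylsilyloxy)-2,3,3a,4,5,6,9,11a-octahydrocyclodeca[b]furan-9-yl acetate, via alkenylchromium 27 (not isolated), via chromium alkoxide 28 (not isolated)
Conditions: CrCl2 (10 equiv), NiCl2 (0.1 equiv), DMF/THF, syringe-pump addition of 26 to 2 mM, rt; then 45 °C; aq. sodium potassium tartrate work-up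
Reagents that add atoms: none
Why: Nickel-catalysed activation of the C5–I bond and transmetalation to chromium give alkenylchromium 27, which adds to the C6 aldehyde (intramolecular Nozaki–Hiyama–Kishi reaction) to give chromium alkoxide 28, whose oxygen then acylates the C12 methyl ester with loss of methoxide. The closest known reaction types are NHK macrocyclisations of iodoalkenyl aldehydes to medium and large rings and the one-pot lactonisation of chromium alkoxides onto a 2-alkoxycarbonylallyl unit in CrCl2-mediated α-methylene-γ-butyrolactone syntheses. Ring A (ten-membered carbocycle) closes by 10-exo-trig addition of C5 to the C6 carbonyl and ring B (γ-lactone) by 5-exo-trig acyl substitution at C12. The new C6 stereocentre is controlled by C7: Felkin–Anh addition with the planar acrylate antiperiplanar to the incoming alkenyl carbon and the tether through C8 held synclinal should give 6R and hence the cis ring fusion, while the Z geometry of C4=C5 is retained because alkenylchromium formation and addition proceed with retention. The step needs chemoselectivity for the aldehyde over the acrylate, acetate and ester (intrinsic to organochromium reagents, with nickel kept low), ring closure over dimerisation (high dilution), and lactonisation by O6 only, which is secured because O8 and O10 are silylated and O3 is acetylated; the O10 silyl ether also prevents a six-membered hemiacetal with C6.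

Step 18
Reactants: 29 (3aR,4R,6R,7E,9R,10Z,11aR)-6,10-dimethyl-3-methylidene-2-oxo-4,6-bis(triethylsilyloxy)-2,3,3a,4,5,6,9,11a-octahydrocyclodeca[b]furan-9-yl acetate
Product: 30 (3aS,4R,6R,7E,9R,10Z,11aR)-4,6-dihydroxy-6,10-dimethyl-3-methylidene-2-oxo-2,3,3a,4,5,6,9,11a-octahydrocyclodeca[b]furan-9-yl acetate
Conditions: HF·pyridine, pyridine, THF, 0 °C → rt
Reagents that add atoms: none
Why: Buffered fluoride desilylation should remove both triethylsilyl ethers without touching the acetate or the α-methylene lactone.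

Step 19
Reactants: 30 (3aS,4R,6R,7E,9R,10Z,11aR)-4,6-dihydroxy-6,10-dimethyl-3-methylidene-2-oxo-2,3,3a,4,5,6,9,11a-octahydrocyclodeca[b]furan-9-yl acetate
Product: 31 (3aS,4R,6R,7E,9R,10Z,11aR)-9-acetoxy-6-hydroxy-6,10-dimethyl-3-methylidene-2-oxo-2,3,3a,4,5,6,9,11a-octahydrocyclodeca[b]furan-4-yl (2Z)-2-methylbut-2-enoate
Conditions: angelic acid, 2,4,6-trichlorobenzoyl chloride, Et3N, toluene, rt; then 30, 75 °C
Reagents that add atoms: angelic acid, C/C=C(/C)C(=O)O
Why: Yamaguchi-type mixed-anhydride esterification without DMAP should acylate the secondary C8 hydroxyl in preference to the tertiary C10 hydroxyl and avoids the nucleophile-induced Z to E isomerisation that would give the tiglate.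

**Compound list**

1 | prop-2-yn-1-ol (propargyl alcohol) | C#CCO | starting material
2 | 3-methyl-2,5-dihydro-1,2-oxamagnesole (chelated Z-alkenylmagnesium alkoxide) | CC1=C[Mg]OC1 | intermediate (not isolated)
3 | (Z)-3-iodo-2-methylprop-2-en-1-ol | I/C=C(/C)CO | intermediate
4 | (Z)-3-iodo-2-methylprop-2-enal | I/C=C(/C)C=O | intermediate
5 | (S)-2-methylglycidol, [(2S)-2-methyloxiran-2-yl]methanol | OC[C@@]1(C)CO1 | starting material
6 | (2R)-2,5-dimethylhex-4-ene-1,2-diol | OC[C@](C)(O)CC=C(C)C | intermediate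
7 | (2R)-2,5-dimethyl-1,2-bis(triethylsilyloxy)hex-4-ene | CC[Si](CC)(CC)OC[C@](C)(O[Si](CC)(CC)CC)CC=C(C)C | intermediate
8 | {[(2R)-2,5-dimethyl-2-(triethylsilyloxy)hex-4-en-1-yl]oxy}dimethylsulfonium chloride | C[S+](C)OC[C@](C)(O[Si](CC)(CC)CC)CC=C(C)C.[Cl-] | intermediate (not isolated)
9 | (2R)-2,5-dimethyl-2-(triethylsilyloxy)hex-4-enal | O=C[C@](C)(O[Si](CC)(CC)CC)CC=C(C)C | intermediate
10 | triethyl{[(3R)-3,6-dimethylhept-5-en-1-yn-3-yl]oxy}silane | C#C[C@](C)(O[Si](CC)(CC)CC)CC=C(C)C | intermediate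
11 | dicyclohexyl[(1E,3R)-3,6-dimethyl-3-(triethylsilyloxy)hepta-1,5-dien-1-yl]borane | C1CCCCC1B(C1CCCCC1)/C=C/[C@](C)(O[Si](CC)(CC)CC)CC=C(C)C | intermediate (not isolated)
12 | [(1E,3R)-3,6-dimethyl-3-(triethylsilyloxy)hepta-1,5-dien-1-yl](methyl)zinc | C[Zn]/C=C/[C@](C)(O[Si](CC)(CC)CC)CC=C(C)C | intermediate (not isolated)
13 | (1Z,3R,4E,6R)-1-iodo-2,6,9-trimethyl-6-(triethylsilyloxy)deca-1,4,8-trien-3-ol | I/C=C(/C)[C@H](O)/C=C/[C@](C)(O[Si](CC)(CC)CC)CC=C(C)C | intermediate
14 | (1Z,3R,4E,6R)-1-iodo-2,6,9-trimethyl-6-(triethylsilyloxy)deca-1,4,8-trien-3-yl acetate | I/C=C(/C)[C@H](OC(C)=O)/C=C/[C@](C)(O[Si](CC)(CC)CC)CC=C(C)C | intermediate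
15 | (1Z,3R,4E,6R)-8,9-dihydroxy-1-iodo-2,6,9-trimethyl-6-(triethylsilyloxy)deca-1,4-dien-3-yl acetate (both C8 epimers) | I/C=C(/C)[C@H](OC(C)=O)/C=C/[C@](C)(O[Si](CC)(CC)CC)CC(O)C(C)(C)O | intermediate (not isolated)
16 | (1Z,3R,4E,6R)-1-iodo-2,6-dimethyl-8-oxo-6-(triethylsilyloxy)octa-1,4-dien-3-yl acetate | I/C=C(/C)[C@H](OC(C)=O)/C=C/[C@](C)(O[Si](CC)(CC)CC)CC=O | intermediate
17 | 1-methoxy-4-[(prop-2-yn-1-yloxy)methyl]benzene | C#CCOCc1ccc(OC)cc1 | intermediate
18 | lithium 3-[(4-methoxybenzyl)oxy]prop-1-yn-1-ide | [Li]C#CCOCc1ccc(OC)cc1 | intermediate (not isolated)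
19 | methyl 4-[(4-methoxybenzyl)oxy]but-2-ynoate | COC(=O)C#CCOCc1ccc(OC)cc1 | intermediate
20 | methyl (2E)-2-(diisobutylalumanyl)-4-[(4-methoxybenzyl)oxy]but-2-enoate | COC(=O)/C(=C\COCc1ccc(OC)cc1)[Al](CC(C)C)CC(C)C | intermediate (not isolated)
21 | methyl (2Z)-4-[(4-methoxybenzyl)oxy]-2-[(4,4,5,5-tetramethyl-1,3,2-dioxaborolan-2-yl)methyl]but-2-enoate | COC(=O)/C(=C\COCc1ccc(OC)cc1)CB1OC(C)(C)C(C)(C)O1 | intermediate
22 | O4-(pinacolboryl) derivative of 23 (borate ester of the C8 oxygen) | I/C=C(/C)[C@H](OC(C)=O)/C=C/[C@](C)(O[Si](CC)(CC)CC)C[C@@H](OB1OC(C)(C)C(C)(C)O1)[C@@H](COCc1ccc(OC)cc1)C(=C)C(=O)OC | intermediate (not isolated)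
23 | methyl (3R,4R,6R,7E,9R,10Z)-9-acetoxy-4-hydroxy-11-iodo-3-{[(4-methoxybenzyl)oxy]methyl}-6,10-dimethyl-2-methylidene-6-(triethylsilyloxy)undeca-7,10-dienoate | I/C=C(/C)[C@H](OC(C)=O)/C=C/[C@](C)(O[Si](CC)(CC)CC)C[C@@H](O)[C@@H](COCc1ccc(OC)cc1)C(=C)C(=O)OC | intermediate
24 | methyl (3R,4R,6R,7E,9R,10Z)-9-acetoxy-11-iodo-3-{[(4-methoxybenzyl)oxy]methyl}-6,10-dimethyl-2-methylidene-4,6-bis(triethylsilyloxy)undeca-7,10-dienoate | I/C=C(/C)[C@H](OC(C)=O)/C=C/[C@](C)(O[Si](CC)(CC)CC)C[C@@H](O[Si](CC)(CC)CC)[C@@H](COCc1ccc(OC)cc1)C(=C)C(=O)OC | intermediate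
25 | methyl (3R,4R,6R,7E,9R,10Z)-9-acetoxy-3-(hydroxymethyl)-11-iodo-6,10-dimethyl-2-methylidene-4,6-bis(triethylsilyloxy)undeca-7,10-dienoate | I/C=C(/C)[C@H](OC(C)=O)/C=C/[C@](C)(O[Si](CC)(CC)CC)C[C@@H](O[Si](CC)(CC)CC)[C@@H](CO)C(=C)C(=O)OC | intermediate
26 | methyl (3S,4R,6R,7E,9R,10Z)-9-acetoxy-3-formyl-11-iodo-6,10-dimethyl-2-methylidene-4,6-bis(triethylsilyloxy)undeca-7,10-dienoate | I/C=C(/C)[C@H](OC(C)=O)/C=C/[C@](C)(O[Si](CC)(CC)CC)C[C@@H](O[Si](CC)(CC)CC)[C@@H](C=O)C(=C)C(=O)OC | intermediate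
27 | C5-dichlorochromium derivative of 26 (iodine replaced by CrCl2, Z geometry retained) | Cl[Cr](Cl)/C=C(/C)[C@H](OC(C)=O)/C=C/[C@](C)(O[Si](CC)(CC)CC)C[C@@H](O[Si](CC)(CC)CC)[C@@H](C=O)C(=C)C(=O)OC | intermediate (not isolated)
28 | dichlorochromium alkoxide of methyl 2-[(1S,2R,3Z,5R,6E,8R,10R)-5-acetoxy-2-hydroxy-4,8-dimethyl-8,10-bis(triethylsilyloxy)cyclodeca-3,6-dien-1-yl]prop-2-enoate | COC(=O)C(=C)[C@@H]1[C@H](O[Cr](Cl)Cl)/C=C(/C)[C@H](OC(C)=O)/C=C/[C@](C)(O[Si](CC)(CC)CC)C[C@H]1O[Si](CC)(CC)CC | intermediate (not isolated)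
29 | (3aR,4R,6R,7E,9R,10Z,11aR)-6,10-dimethyl-3-methylidene-2-oxo-4,6-bis(triethylsilyloxy)-2,3,3a,4,5,6,9,11a-octahydrocyclodeca[b]furan-9-yl acetate | C=C1C(=O)O[C@@H]2/C=C(/C)[C@H](OC(C)=O)/C=C/[C@](C)(O[Si](CC)(CC)CC)C[C@@H](O[Si](CC)(CC)CC)[C@H]12 | intermediate
30 | (3aS,4R,6R,7E,9R,10Z,11aR)-4,6-dihydroxy-6,10-dimethyl-3-methylidene-2-oxo-2,3,3a,4,5,6,9,11a-octahydrocyclodeca[b]furan-9-yl acetate | C=C1C(=O)O[C@@H]2/C=C(/C)[C@H](OC(C)=O)/C=C/[C@](C)(O)C[C@@H](O)[C@H]12 | intermediate
31 | (3aS,4R,6R,7E,9R,10Z,11aR)-9-acetoxy-6-hydroxy-6,10-dimethyl-3-methylidene-2-oxo-2,3,3a,4,5,6,9,11a-octahydrocyclodeca[b]furan-4-yl (2Z)-2-methylbut-2-enoate (CNP0181631.1) | C=C1C(=O)O[C@@H]2/C=C(/C)[C@H](OC(C)=O)/C=C/[C@](C)(O)C[C@@H](OC(=O)/C(C)=C\C)[C@H]12 | target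

**Step count and risks**

Total step count: 19. Longest linear sequence: 14 steps (from 5 through steps 3–9 and 13–19 to 31).

Steps most likely to fail:

Step 17. The aldehyde may epimerise at C7 or isomerise before it is captured. The alkenylchromium may add to the wrong carbonyl face, giving the 6-epimer and then a trans-fused lactone. Intermolecular coupling or simple reduction of the C–I bond may compete, and acyl transfer from the chromium alkoxide may be incomplete. The fallback separates C–C bond formation, control of C6 and lactonisation. It sets out from 26 and comes back at 29. The same NiCl2/CrCl2 ring closure is run at 0 °C in THF/DMF and quenched cold, so that the ring-closed hydroxy ester is intercepted before it lactonises. If this is the 6-epimer, methyl 2-[(1R,2S,3Z,5R,6E,8R,10R)-5-acetoxy-2-hydroxy-4,8-dimethyl-8,10-bis(triethylsilyloxy)cyclodeca-3,6-dien-1-yl]prop-2-enoate F1, it is oxidised with DMP to the ring enone, methyl 2-[(1S,3Z,5R,6E,8R,10R)-5-acetoxy-4,8-dimethyl-2-oxo-8,10-bis(triethylsilyloxy)cyclodeca-3,6-dien-1-yl]prop-2-enoate F2. The ketone is then reduced under reagent control (Corey–Bakshi–Shibata oxazaborolidine with catecholborane, the antipode being chosen by screening) to the (2R)-alcohol, methyl 2-[(1R,2R,3Z,5R,6E,8R,10R)-5-acetoxy-2-hydroxy-4,8-dimethyl-8,10-bis(triethylsilyloxy)cyclodeca-3,6-dien-1-yl]prop-2-enoate F3, which is closed to 29 with PPTS in CH2Cl2.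

Step 13. The electron-poor boronate may add too slowly to the β-branched aldehyde, facial control by the phosphoric acid may be insufficient for this boronate, and the adduct may lactonise onto C12 during work-up. The fallback moves stereocontrol from the catalyst to an auxiliary on boron and needs no acid. It sets out from 21 and comes back at 23. Treatment of 21 with KHF2 gives potassium {(2Z)-2-(methoxycarbonyl)-4-[(4-methoxybenzyl)oxy]but-2-en-1-yl}trifluoroborate F4. TMSCl and diisopropyl (2R,3R)-tartrate convert this into the tartrate-modified allylboronate, diisopropyl (4R,5R)-2-{(2Z)-2-(methoxycarbonyl)-4-[(4-methoxybenzyl)oxy]but-2-en-1-yl}-1,3,2-dioxaborolane-4,5-dicarboxylate F5. This more Lewis-acidic reagent should add to 16 without catalyst (toluene, 4 Å MS, −78 °C → rt) through the same chair transition state. The (R,R)-tartrate is taken because it directs Si-face addition in the parent allyl- and crotylboronates. The adduct is the tartrate borate of the C8 oxygen, O4-boryl derivative of 23 F6, which is hydrolysed at pH 7 to 23.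

Step 19. Acylation of the hindered C8 hydroxyl may be slow, and on prolonged heating with base the angelate may isomerise to the tiglate or O8 may translactonise onto C12. The fallback builds the angelate double bond on the molecule instead of transferring it. It sets out from 30 and comes back at 31. Carbodiimide coupling (EDC, DMAP, CH2Cl2, 0 °C) of 30 with 2-(diphenoxyphosphoryl)propanoic acid gives the C8 phosphonopropanoate, (3aS,4R,6R,7E,9R,10Z,11aR)-9-acetoxy-6-hydroxy-6,10-dimethyl-3-methylidene-2-oxo-2,3,3a,4,5,6,9,11a-octahydrocyclodeca[b]furan-4-yl 2-(diphenoxyphosphoryl)propanoate F7. A Z-selective Horner–Wadsworth–Emmons reaction of the Ando type with acetaldehyde (DBU, NaI, THF, −78 → 0 °C) then gives 31.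

Further compounds
F1 | step 17 | methyl 2-[(1R,2S,3Z,5R,6E,8R,10R)-5-acetoxy-2-hydroxy-4,8-dimethyl-8,10-bis(triethylsilyloxy)cyclodeca-3,6-dien-1-yl]prop-2-enoate | COC(=O)C(=C)[C@@H]1[C@@H](O)/C=C(/C)[C@H](OC(C)=O)/C=C/[C@](C)(O[Si](CC)(CC)CC)C[C@H]1O[Si](CC)(CC)CC
F2 | step 17 | methyl 2-[(1S,3Z,5R,6E,8R,10R)-5-acetoxy-4,8-dimethyl-2-oxo-8,10-bis(triethylsilyloxy)cyclodeca-3,6-dien-1-yl]prop-2-enoate | COC(=O)C(=C)[C@@H]1C(=O)/C=C(/C)[C@H](OC(C)=O)/C=C/[C@](C)(O[Si](CC)(CC)CC)C[C@H]1O[Si](CC)(CC)CC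
F3 | step 17 | methyl 2-[(1R,2R,3Z,5R,6E,8R,10R)-5-acetoxy-2-hydroxy-4,8-dimethyl-8,10-bis(triethylsilyloxy)cyclodeca-3,6-dien-1-yl]prop-2-enoate | COC(=O)C(=C)[C@@H]1[C@H](O)/C=C(/C)[C@H](OC(C)=O)/C=C/[C@](C)(O[Si](CC)(CC)CC)C[C@H]1O[Si](CC)(CC)CC
F4 | step 13 | potassium {(2Z)-2-(methoxycarbonyl)-4-[(4-methoxybenzyl)oxy]but-2-en-1-yl}trifluoroborate | COC(=O)/C(=C\COCc1ccc(OC)cc1)C[B-](F)(F)F.[K+]
F5 | step 13 | diisopropyl (4R,5R)-2-{(2Z)-2-(methoxycarbonyl)-4-[(4-methoxybenzyl)oxy]but-2-en-1-yl}-1,3,2-dioxaborolane-4,5-dicarboxylate | COC(=O)/C(=C\COCc1ccc(OC)cc1)CB1O[C@@H](C(=O)OC(C)C)[C@H](C(=O)OC(C)C)O1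
F6 | step 13 | O4-[(4R,5R)-4,5-bis(isopropoxycarbonyl)-1,3,2-dioxaborolan-2-yl] derivative of 23 | I/C=C(/C)[C@H](OC(C)=O)/C=C/[C@](C)(O[Si](CC)(CC)CC)C[C@@H](OB1O[C@@H](C(=O)OC(C)C)[C@H](C(=O)OC(C)C)O1)[C@@H](COCc1ccc(OC)cc1)C(=C)C(=O)OC
F7 | step 19 | (3aS,4R,6R,7E,9R,10Z,11aR)-9-acetoxy-6-hydroxy-6,10-dimethyl-3-methylidene-2-oxo-2,3,3a,4,5,6,9,11a-octahydrocyclodeca[b]furan-4-yl 2-(diphenoxyphosphoryl)propanoate (both epimers at the phosphonate carbon) | C=C1C(=O)O[C@@H]2/C=C(/C)[C@H](OC(C)=O)/C=C/[C@](C)(O)C[C@@H](OC(=O)C(C)P(=O)(Oc3ccccc3)Oc3ccccc3)[C@H]12
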